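The route rests on cutting the C11–C12 bond, which links the CH2 on C9 of ring B to the allylic CH2 of the side chain. The key step exploits that C12 is the γ-carbon of the C13=C14–C15 (E)-enoic acid, hence an allylic electrophile, while C11 is a primary carbon exocyclic to ring B. A nickel-catalysed sp3–sp3 Negishi coupling joins a C11 alkylzinc, carrying the finished bicyclic core, to methyl (E)-4-bromo-3-methylbut-2-enoate and installs the whole side chain with its E geometry in one operation. The zinc reagent comes from an iodide made from andrographolide by oxidative excision of its native side chain, inversion at C3, olefin transposition and Barton iododecarboxylation.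

Key step: step 8

Remark: labdane numbering is used (ring A = C1–C5, C10; ring B = C5–C10; C19 = axial CH2O on C4; C20 = methyl on C10). α is the face of the C10 methyl (H-5 and H-9 are β), so the target is 3β-acetoxy (axial), (3S,4R,5S,9R,10S).
Assumption: andrographolide and methyl (E)-4-bromo-3-methylbut-2-enoate are bought, the bromide as the pure E isomer.

Step 1
Reactants: 1 andrographolide
Product: 2 19-O-(tert-butyldimethylsilyl)andrographolide
Conditions: TBSCl, imidazole, DMF, 0 °C
Reagents that add atoms: tert-butyldimethylsilyl chloride, CC(C)(C)[Si](C)(C)Cl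
Why: Imidazole-promoted silylation should be fastest at the primary C19 hydroxyl, the hindered secondary C3 and the secondary allylic C14 hydroxyls reacting more slowly, and no stereocentre is touched (selective silyl ether formation).

Step 2
Reactants: 2 19-O-(tert-butyldimethylsilyl)andrographolide
Product: 3 19-(tert-butyldimethylsilyloxy)-3α-hydroxy-13,14,15,16-tetranor-5β,9βH,10α-labd-8(17)-en-12-al
Conditions: KMnO4, MgSO4, acetone–H2O, −20 °C
Reagents that add atoms: potassium permanganate, [K+].[O-][Mn](=O)(=O)=O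
Why: Permanganate [3+2] addition should be fastest at the electron-poor, conjugated C12=C13 alkylidene-lactone bond and the resulting manganate ester fragments to the C12 aldehyde, while the isolated 8(17)-methylene reacts more slowly in the cold with limited oxidant (oxidative olefin cleavage).

Step 3
Reactants: 3 19-(tert-butyldimethylsilyloxy)-3α-hydroxy-13,14,15,16-tetranor-5β,9βH,10α-labd-8(17)-en-12-al
Product: 4 19-(tert-butyldimethylsilyloxy)-3α-hydroxy-13,14,15,16-tetranor-5β,9βH,10α-labd-7-en-12-al
Conditions: Co(salen-tBu,tBu)Cl (cat.), PhSiH3 (cat.), PhH, rt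
Reagents that add atoms: none
Why: Cobalt-hydride hydrogen-atom transfer to C17 gives the tertiary C8 radical, which should return a hydrogen atom from the unhindered C7 methylene and not from the shielded tertiary C9–H, so the trisubstituted Δ7 olefin forms and C9 is untouched (olefin isomerisation by metal-hydride hydrogen-atom transfer).

Step 4
Reactants: 4 19-(tert-butyldimethylsilyloxy)-3α-hydroxy-13,14,15,16-tetranor-5β,9βH,10α-labd-7-en-12-al
Product: 5 19-(tert-butyldimethylsilyloxy)-3-oxo-13,14,15,16-tetranor-5β,9βH,10α-labd-7-en-12-oic acid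
Conditions: PDC, DMF, rt
Reagents that add atoms: pyridinium dichromate, c1cc[nH+]cc1.c1cc[nH+]cc1.[O-][Cr](=O)(=O)O[Cr](=O)(=O)[O-]
Why: PDC in DMF should oxidise the non-conjugated aldehyde to the acid and the equatorial C3 alcohol to the ketone in one operation, the quaternary C4 ruling out β-elimination of the silyloxy group (chromium(VI) oxidation).

Step 5
Reactants: 5 19-(tert-butyldimethylsilyloxy)-3-oxo-13,14,15,16-tetranor-5β,9βH,10α-labd-7-en-12-oic acid
Product: 6 19-(tert-butyldimethylsilyloxy)-3β-hydroxy-13,14,15,16-tetranor-5β,9βH,10α-labd-7-en-12-oic acid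
Conditions: L-Selectride, THF, −78 °C; aq NH4Cl
Reagents that add atoms: none
Why: The bulky trialkylborohydride should add along the equatorial trajectory because the axial one is blocked by the syn-axial hydrogens on C1 and C5, which sets the axial 3β-alcohol (C3 inverted relative to andrographolide) while the lithium carboxylate stays inert (selectride reduction).

Step 6
Reactants: 6 19-(tert-butyldimethylsilyloxy)-3β-hydroxy-13,14,15,16-tetranor-5β,9βH,10α-labd-7-en-12-oic acid
Product: 8 11-iodo-19-(tert-butyldimethylsilyloxy)-12,13,14,15,16-pentanor-5β,9βH,10α-labd-7-en-3β-ol, via thiohydroxamate ester 7 (not isolated)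
Conditions: N-hydroxypyridine-2-thione, DCC, DMAP (cat.), CH2Cl2, 0 °C, dark; then CHI3, PhH, hν, rt
Reagents that add atoms: iodoform, IC(I)I
Why: Photolysis of the thiohydroxamate ester releases CO2 and the primary C11 radical, which should abstract iodine from iodoform faster than the reversible 3-exo closure onto the Δ7 olefin can divert it, and no stereocentre is involved (Barton decarboxylative iodination).

Step 7
Reactants: 8 11-iodo-19-(tert-butyldimethylsilyloxy)-12,13,14,15,16-pentanor-5β,9βH,10α-labd-7-en-3β-ol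
Product: 9 11-iodo-19-(tert-butyldimethylsilyloxy)-12,13,14,15,16-pentanor-5β,9βH,10α-labd-7-en-3β-yl acetate
Conditions: Ac2O, Et3N, DMAP, CH2Cl2, rt
Reagents that add atoms: acetic anhydride, CC(=O)OC(C)=O
Why: DMAP-catalysed acylation should esterify the hindered axial C3 hydroxyl, the only free hydroxyl in 8, with retention at C3 (O-acetylation).

Step 8
Reactants: 9 11-iodo-19-(tert-butyldimethylsilyloxy)-12,13,14,15,16-pentanor-5β,9βH,10α-labd-7-en-3β-yl acetate; 10 methyl (2E)-4-bromo-3-methylbut-2-enoate
Product: 12 methyl (13E)-3β-acetoxy-19-(tert-butyldimethylsilyloxy)-5β,9βH,10α-labda-7,13-dien-15-oate, via alkylzinc iodide 11 (not isolated)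
Conditions: Zn dust (I2-activated), DMA, 60 °C; decanted onto 10, NiCl2·glyme (10 mol%), i-Pr-Pybox (13 mol%), NaCl, DMA–DMF, −10 °C to rt
Reagents that add atoms: none
Why: Zinc inserts into the primary C11–I bond to give alkylzinc iodide 11, which tolerates the acetate and the silyl ether; the Ni–pybox catalyst ionises the allylic bromide to an η3-allylnickel carrying the ester syn, takes up the alkyl group from zinc and forms the C11–C12 bond by reductive elimination at the unsubstituted allyl terminus. The closest known reaction is the Ni/pybox-catalysed Negishi coupling of alkylzinc halides with allylic halides, which for γ-halo-α,β-unsaturated esters is γ-selective. No ring is closed and no stereocentre is created; the E geometry of C13=C14 is controlled by the syn-allyl, which the E bromide enters directly and which is also the more stable isomer, so any Z bromide should converge on it. The selectivities needed are attack at C12 over C14, secured by the unhindered CH2 terminus and the retained conjugation with the ester, and cross-coupling over β-hydride elimination from the C11–Ni species, secured by the tridentate ligand.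

Step 9
Reactants: 12 methyl (13E)-3β-acetoxy-19-(tert-butyldimethylsilyloxy)-5β,9βH,10α-labda-7,13-dien-15-oate
Product: 14 (13E)-3β-acetoxy-19-hydroxy-5β,9βH,10α-labda-7,13-dien-15-oic acid, via silyl ether acid 13 (not isolated)
Conditions: LiI, EtOAc, reflux; then 1 M HCl, THF, rt
Reagents that add atoms: none
Why: Iodide should attack the ester methyl group by SN2 and so cleave the methyl ester without touching the secondary acetate, and dilute acid then removes the primary silyl ether; acyl migration is excluded because the C3 and C19 oxygens are anti on ring A (nucleophilic ester dealkylation, then desilylation).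

Compound list
1 | andrographolide, (12E,14S)-3α,14,19-trihydroxy-5β,9βH,10α-labda-8(17),12-dien-16,15-olide | O[C@@H]1CC[C@]2(C)[C@H](CCC(=C)[C@H]2C/C=C3/C(=O)OC[C@H]3O)[C@]1(C)CO | starting material
2 | 19-O-(tert-butyldimethylsilyl)andrographolide | O[C@@H]1CC[C@]2(C)[C@H](CCC(=C)[C@H]2C/C=C3/C(=O)OC[C@H]3O)[C@]1(C)CO[Si](C)(C)C(C)(C)C | intermediate
3 | 19-(tert-butyldimethylsilyloxy)-3α-hydroxy-13,14,15,16-tetranor-5β,9βH,10α-labd-8(17)-en-12-al | O[C@@H]1CC[C@]2(C)[C@H](CCC(=C)[C@H]2CC=O)[C@]1(C)CO[Si](C)(C)C(C)(C)C | intermediate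
4 | 19-(tert-butyldimethylsilyloxy)-3α-hydroxy-13,14,15,16-tetranor-5β,9βH,10α-labd-7-en-12-al | O[C@@H]1CC[C@]2(C)[C@H](CC=C(C)[C@H]2CC=O)[C@]1(C)CO[Si](C)(C)C(C)(C)C | intermediate
5 | 19-(tert-butyldimethylsilyloxy)-3-oxo-13,14,15,16-tetranor-5β,9βH,10α-labd-7-en-12-oic acid | O=C1CC[C@]2(C)[C@H](CC=C(C)[C@H]2CC(=O)O)[C@]1(C)CO[Si](C)(C)C(C)(C)C | intermediate
6 | 19-(tert-butyldimethylsilyloxy)-3β-hydroxy-13,14,15,16-tetranor-5β,9βH,10α-labd-7-en-12-oic acid (axial 3-OH) | O[C@H]1CC[C@]2(C)[C@H](CC=C(C)[C@H]2CC(=O)O)[C@]1(C)CO[Si](C)(C)C(C)(C)C | intermediate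
7 | 2-thioxopyridin-1(2H)-yl (thiohydroxamate) ester of acid 6 | O[C@H]1CC[C@]2(C)[C@H](CC=C(C)[C@H]2CC(=O)ON3C=CC=CC3=S)[C@]1(C)CO[Si](C)(C)C(C)(C)C | intermediate
8 | 11-iodo-19-(tert-butyldimethylsilyloxy)-12,13,14,15,16-pentanor-5β,9βH,10α-labd-7-en-3β-ol | O[C@H]1CC[C@]2(C)[C@H](CC=C(C)[C@H]2CI)[C@]1(C)CO[Si](C)(C)C(C)(C)C | intermediate
9 | 11-iodo-19-(tert-butyldimethylsilyloxy)-12,13,14,15,16-pentanor-5β,9βH,10α-labd-7-en-3β-yl acetate | CC(=O)O[C@H]1CC[C@]2(C)[C@H](CC=C(C)[C@H]2CI)[C@]1(C)CO[Si](C)(C)C(C)(C)C | intermediate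
10 | methyl (2E)-4-bromo-3-methylbut-2-enoate | COC(=O)/C=C(\C)CBr | starting material
11 | C11 alkylzinc iodide derived from 9 | CC(=O)O[C@H]1CC[C@]2(C)[C@H](CC=C(C)[C@H]2C[Zn]I)[C@]1(C)CO[Si](C)(C)C(C)(C)C | intermediate
12 | methyl (13E)-3β-acetoxy-19-(tert-butyldimethylsilyloxy)-5β,9βH,10α-labda-7,13-dien-15-oate | CC(=O)O[C@H]1CC[C@]2(C)[C@H](CC=C(C)[C@H]2CC/C(C)=C/C(=O)OC)[C@]1(C)CO[Si](C)(C)C(C)(C)C | intermediate
13 | (13E)-3β-acetoxy-19-(tert-butyldimethylsilyloxy)-5β,9βH,10α-labda-7,13-dien-15-oic acid | CC(=O)O[C@H]1CC[C@]2(C)[C@H](CC=C(C)[C@H]2CC/C(C)=C/C(=O)O)[C@]1(C)CO[Si](C)(C)C(C)(C)C | intermediate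
14 | (13E)-3β-acetoxy-19-hydroxy-5β,9βH,10α-labda-7,13-dien-15-oic acid, (3S,4R,5S,9R,10S) | CC(=O)O[C@H]1CC[C@]2(C)[C@H](CC=C(C)[C@H]2CC/C(C)=C/C(=O)O)[C@]1(C)CO | target

Total step count: 9. Longest linear sequence: 9 steps (1 to 14); bromide 10 is bought.

Steps most likely to fail

Step 8: the coupling may lose material through β-hydride elimination or protonation of the organozinc. It may also form the C–C bond at C14 instead of C12, or erode the E geometry through syn/anti isomerisation of the allylnickel. Fallback: from iodide 9, a tin hydride-mediated Giese addition of the C11 radical to methyl vinyl ketone (Bu3SnH, AIBN, PhH, 80 °C) would form the same C11–C12 bond and give the 14,15-dinor-13-ketone F1. Horner–Wadsworth–Emmons olefination with trimethyl phosphonoacetate and NaH in THF would then build C13=C14 and, after removal of the minor Z isomer, return to ester 12.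

Step 2: the cleavage may suffer from competing attack on the 8(17)-methylene or from over-oxidation of the aldehyde. Fallback: from silyl ether 2, nucleophilic epoxidation (t-BuOOH, Triton B, THF, 0 °C), which addresses only the electron-poor C12=C13 bond, would give the 12,13-epoxide F2. Periodic acid in aqueous THF would cleave it and return to aldehyde 3.

Step 3: the isomerisation may run on to the tetrasubstituted Δ8(9) olefin, or stall through quenching of the cobalt hydride. Fallback: from aldehyde 3, the exocyclic olefin is kept and the order of events is changed. PDC oxidation would give the exocyclic keto acid F3, L-Selectride the exocyclic 3β-hydroxy acid F4, and Barton iodination via the exocyclic thiohydroxamate ester F5 the exocyclic iodide F6, in which no carbonyl oxygen can trap a cation at C8. Acid-catalysed equilibration through the tertiary C8 cation (TsOH, PhH, 60 °C), with removal of the Δ8(9) isomer on AgNO3-silica, would return to iodide 8.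

Further compounds
F1 | step 8 | 3β-acetoxy-19-(tert-butyldimethylsilyloxy)-14,15-dinor-5β,9βH,10α-labd-7-en-13-one | CC(=O)O[C@H]1CC[C@]2(C)[C@H](CC=C(C)[C@H]2CCC(C)=O)[C@]1(C)CO[Si](C)(C)C(C)(C)C
F2 | step 2 | 12,13-epoxy-19-O-(tert-butyldimethylsilyl)andrographolide (mixture at C12 and C13) | O[C@@H]1CC[C@]2(C)[C@H](CCC(=C)[C@H]2CC3OC34C(=O)OC[C@H]4O)[C@]1(C)CO[Si](C)(C)C(C)(C)C
F3 | step 3 | 19-(tert-butyldimethylsilyloxy)-3-oxo-13,14,15,16-tetranor-5β,9βH,10α-labd-8(17)-en-12-oic acid | O=C1CC[C@]2(C)[C@H](CCC(=C)[C@H]2CC(=O)O)[C@]1(C)CO[Si](C)(C)C(C)(C)C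
F4 | step 3 | 19-(tert-butyldimethylsilyloxy)-3β-hydroxy-13,14,15,16-tetranor-5β,9βH,10α-labd-8(17)-en-12-oic acid | O[C@H]1CC[C@]2(C)[C@H](CCC(=C)[C@H]2CC(=O)O)[C@]1(C)CO[Si](C)(C)C(C)(C)C
F5 | step 3 | 2-thioxopyridin-1(2H)-yl (thiohydroxamate) ester of F4 | O[C@H]1CC[C@]2(C)[C@H](CCC(=C)[C@H]2CC(=O)ON3C=CC=CC3=S)[C@]1(C)CO[Si](C)(C)C(C)(C)C
F6 | step 3 | 11-iodo-19-(tert-butyldimethylsilyloxy)-12,13,14,15,16-pentanor-5β,9βH,10α-labd-8(17)-en-3β-ol | O[C@H]1CC[C@]2(C)[C@H](CCC(=C)[C@H]2CI)[C@]1(C)CO[Si](C)(C)C(C)(C)C
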